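**Retrosynthetic overview**
- The target is made in the last step by a one-pot sequence: a 2-silyloxyfuran/ynone Diels–Alder benzannulation builds ring A with all three oxygens in place, then ring-closing metathesis closes the 2H-pyran; the chalcone arm arrives in the dienophile.
- The diene comes from a 3-vinyl-4-alkoxybutenolide (tetronate), made by iodination/Stille coupling of the tetronate that an intramolecular Wittig reaction (Ph3P=C=C=O) forms from a linalyl glycolate.
- The C2 stereocentre is the carbinol carbon of (S)-linalool; its C–O bond is never broken. The side-chain tertiary alcohol comes from a Mukaiyama hydration at the glycolate stage.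
- The enynone dienophile comes from methyl p-coumarate by a one-pot Weinreb amide formation/ethynyl Grignard addition.
- Ring order: sacrificial butenolide, then benzene ring A and the pyran ring together in the final operation.

Assumption: (S)-(+)-linalool (coriandrol) is bought as chiral-pool material of ≥98% ee.

**Step 1**
Reactants: 1 (S)-linalool; 2 acetoxyacetyl chloride
Product: 4 (3S)-3,7-dimethylocta-1,6-dien-3-yl 2-hydroxyacetate, via linalyl acetoxyacetate 3 (not isolated)
Conditions: n-BuLi, THF, −78 °C; 2, −78 → 0 °C; then K2CO3 (cat.), MeOH, 0 °C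
Reagents that add atoms: none
Why: O-acylation of the lithium tert-alkoxide by the acid chloride, then chemoselective transesterification (methanolysis) of the unhindered acetate; the linalool C–O bond is untouched, so the stereocentre is carried over.

**Step 2**
Reactants: 4 (3S)-3,7-dimethylocta-1,6-dien-3-yl 2-hydroxyacetate
Product: 5 (3S)-7-hydroxy-3,7-dimethyloct-1-en-3-yl 2-hydroxyacetate
Conditions: Co(acac)2 (10 mol %), PhSiH3, O2 (1 atm), THF, 23 °C; then PPh3
Reagents that add atoms: dioxygen O=O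
Why: Mukaiyama hydration (cobalt hydride hydrogen-atom transfer, Markovnikov) takes the electron-rich trisubstituted alkene via its tertiary radical and leaves the hindered monosubstituted vinyl group next to the quaternary carbon.

**Step 3**
Reactants: 5 (3S)-7-hydroxy-3,7-dimethyloct-1-en-3-yl 2-hydroxyacetate; 6 (triphenylphosphoranylidene)ketene
Product: 7 4-{[(3S)-7-hydroxy-3,7-dimethyloct-1-en-3-yl]oxy}furan-2(5H)-one
Conditions: THF, 60 °C
Reagents that add atoms: none
Why: Domino addition/intramolecular Wittig olefination: the primary OH adds to the cumulated ylide and the resulting ester ylide olefinates the glycolate ester carbonyl, so the tertiary alkoxy group becomes the C4 enol-ether oxygen of a tetronate without any bond to the stereocentre being made or broken.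

**Step 4**
Reactants: 7 4-{[(3S)-7-hydroxy-3,7-dimethyloct-1-en-3-yl]oxy}furan-2(5H)-one
Product: 8 4-{[(3S)-7-hydroxy-3,7-dimethyloct-1-en-3-yl]oxy}-3-iodofuran-2(5H)-one
Conditions: NIS, MeCN, 0 → 23 °C, dark
Reagents that add atoms: N-iodosuccinimide O=C1CCC(=O)N1I
Why: Electrophilic iodination at C3, the nucleophilic α-carbon of the vinylogous carbonate (β-alkoxybutenolide).

**Step 5**
Reactants: 8 4-{[(3S)-7-hydroxy-3,7-dimethyloct-1-en-3-yl]oxy}-3-iodofuran-2(5H)-one; 9 tributyl(vinyl)stannane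
Product: 10 3-ethenyl-4-{[(3S)-7-hydroxy-3,7-dimethyloct-1-en-3-yl]oxy}furan-2(5H)-one
Conditions: Pd2(dba)3 (2.5 mol %), AsPh3 (10 mol %), CuI (10 mol %), DMF, 23 °C
Reagents that add atoms: none
Why: Stille cross-coupling of an electron-poor alkenyl iodide at room temperature, where oxidative addition into C–I should outrun ionisation of the tertiary allylic vinylogous ester.

**Step 6**
Reactants: 11 methyl (2E)-3-(4-hydroxyphenyl)prop-2-enoate; 12 ethynylmagnesium bromide
Product: 14 (1E)-1-(4-hydroxyphenyl)pent-1-en-4-yn-3-one, via Weinreb amide 13 (not isolated)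
Conditions: MeNHOMe·HCl, i-PrMgCl, THF, −20 °C; then 12, −20 → 0 °C; inverse quench into cold 1 M HCl
Reagents that add atoms: none
Why: One-pot ester → Weinreb amide → ketone: the chloromagnesium amide converts the ester to the Weinreb amide, whose chelated tetrahedral adduct with the alkynyl Grignard reagent collapses to the ynone only on acidic quench, so there is no over-addition.

**Step 7**
Reactants: 10 3-ethenyl-4-{[(3S)-7-hydroxy-3,7-dimethyloct-1-en-3-yl]oxy}furan-2(5H)-one; 14 (1E)-1-(4-hydroxyphenyl)pent-1-en-4-yn-3-one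
Product: 20 (2E)-1-[(2S)-5,8-dihydroxy-2-(4-hydroxy-4-methylpentyl)-2-methyl-2H-chromen-6-yl]-3-(4-hydroxyphenyl)prop-2-en-1-one, via bis-silyl silyloxyfuran 15 (not isolated), via O-silyl enynone 16 (not isolated), via oxanorbornadiene cycloadduct 17 (not isolated), via divinyl aryl ether 18 (not isolated), via silylated chromene 19 (not isolated)
Conditions: 10, TMSCl, LiHMDS, THF, −78 °C; then 16 (from 14, BSA, THF, 23 °C), −78 → 23 °C; then Hoveyda–Grubbs II (5 mol %), 45 °C; then citric acid (cat.), MeOH, 23 °C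
Reagents that add atoms: none
Why: Proposed new method: the 2-silyloxy-4-alkoxyfuran attacks the ynone β-CH with its unsubstituted C5 (vinylogous ketene-acetal and enol-ether β-carbon) in a polar Diels–Alder reaction, the oxa-bridge opens at the silyl ketal carbon and tautomerises to the hydroquinone (ring A, acyl ortho to the new OH and para to the tertiary ether oxygen), and ring-closing metathesis of the two vinyl groups then closes the 2H-pyran, so C2 is simply the linalool carbinol carbon and no o-quinone methide or ring-opened 2H-pyran is passed; the closest known reaction types are the 2-alkoxy-/2-silyloxyfuran–alkyne Diels–Alder route to hydroquinone monoethers and the RCM of 2-vinylaryl 1,1-disubstituted allyl ethers to 2,2-disubstituted 2H-chromenes.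

**Compound list**
1 | (S)-(+)-linalool, (3S)-3,7-dimethylocta-1,6-dien-3-ol | CC(C)=CCC[C@@](O)(C)C=C | starting material
2 | acetoxyacetyl chloride | CC(=O)OCC(Cl)=O | starting material
3 | (3S)-3,7-dimethylocta-1,6-dien-3-yl 2-acetoxyacetate | CC(C)=CCC[C@@](OC(=O)COC(C)=O)(C)C=C | intermediate
4 | (3S)-3,7-dimethylocta-1,6-dien-3-yl 2-hydroxyacetate | CC(C)=CCC[C@@](OC(=O)CO)(C)C=C | intermediate
5 | (3S)-7-hydroxy-3,7-dimethyloct-1-en-3-yl 2-hydroxyacetate | CC(C)(O)CCC[C@@](OC(=O)CO)(C)C=C | intermediate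
6 | (triphenylphosphoranylidene)ketene | O=C=C=P(c1ccccc1)(c1ccccc1)c1ccccc1 | starting material
7 | 4-{[(3S)-7-hydroxy-3,7-dimethyloct-1-en-3-yl]oxy}furan-2(5H)-one | CC(C)(O)CCC[C@@](OC1=CC(=O)OC1)(C)C=C | intermediate
8 | 4-{[(3S)-7-hydroxy-3,7-dimethyloct-1-en-3-yl]oxy}-3-iodofuran-2(5H)-one | CC(C)(O)CCC[C@@](OC1=C(I)C(=O)OC1)(C)C=C | intermediate
9 | tributyl(vinyl)stannane | C=C[Sn](CCCC)(CCCC)CCCC | starting material
10 | 3-ethenyl-4-{[(3S)-7-hydroxy-3,7-dimethyloct-1-en-3-yl]oxy}furan-2(5H)-one | CC(C)(O)CCC[C@@](OC1=C(C=C)C(=O)OC1)(C)C=C | intermediate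
11 | methyl (2E)-3-(4-hydroxyphenyl)prop-2-enoate (methyl p-coumarate) | COC(=O)/C=C/c1ccc(O)cc1 | starting material
12 | ethynylmagnesium bromide | C#C[Mg]Br | starting material
13 | (2E)-3-(4-hydroxyphenyl)-N-methoxy-N-methylprop-2-enamide (present as its magnesium phenoxide) | CON(C)C(=O)/C=C/c1ccc(O)cc1 | intermediate
14 | (1E)-1-(4-hydroxyphenyl)pent-1-en-4-yn-3-one | C#CC(=O)/C=C/c1ccc(O)cc1 | intermediate
15 | {[3-ethenyl-4-({(3S)-3,7-dimethyl-7-[(trimethylsilyl)oxy]oct-1-en-3-yl}oxy)furan-2-yl]oxy}trimethylsilane | C[Si](C)(C)OC(C)(C)CCC[C@@](Oc1coc(O[Si](C)(C)C)c1C=C)(C)C=C | intermediate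
16 | (1E)-1-{4-[(trimethylsilyl)oxy]phenyl}pent-1-en-4-yn-3-one | C#CC(=O)/C=C/c1ccc(O[Si](C)(C)C)cc1 | intermediate
17 | 7-oxabicyclo[2.2.1]hepta-2,5-diene cycloadduct: 1-OSiMe3, 2-[(2E)-3-(4-trimethylsilyloxyphenyl)prop-2-enoyl], 5-{(3S)-3,7-dimethyl-7-[(trimethylsilyl)oxy]oct-1-en-3-yl}oxy, 6-ethenyl; both bridgehead diastereomers | C[Si](C)(C)OC(C)(C)CCC[C@@](OC1=C(C=C)C2(O[Si](C)(C)C)OC1C=C2C(=O)/C=C/c1ccc(O[Si](C)(C)C)cc1)(C)C=C | intermediate
18 | (2E)-1-[4-({(3S)-3,7-dimethyl-7-[(trimethylsilyl)oxy]oct-1-en-3-yl}oxy)-3-ethenyl-5-hydroxy-2-[(trimethylsilyl)oxy]phenyl]-3-{4-[(trimethylsilyl)oxy]phenyl}prop-2-en-1-one | C[Si](C)(C)OC(C)(C)CCC[C@@](Oc1c(O)cc(C(=O)/C=C/c2ccc(O[Si](C)(C)C)cc2)c(O[Si](C)(C)C)c1C=C)(C)C=C | intermediate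
19 | (2E)-1-[(2S)-8-hydroxy-2-methyl-2-{4-methyl-4-[(trimethylsilyl)oxy]pentyl}-5-[(trimethylsilyl)oxy]-2H-chromen-6-yl]-3-{4-[(trimethylsilyl)oxy]phenyl}prop-2-en-1-one | C[Si](C)(C)OC(C)(C)CCC[C@@]1(C)C=Cc2c(O[Si](C)(C)C)c(C(=O)/C=C/c3ccc(O[Si](C)(C)C)cc3)cc(O)c2O1 | intermediate
20 | (2E)-1-[(2S)-5,8-dihydroxy-2-(4-hydroxy-4-methylpentyl)-2-methyl-2H-chromen-6-yl]-3-(4-hydroxyphenyl)prop-2-en-1-one | CC(C)(O)CCC[C@@]1(C)C=Cc2c(O)c(C(=O)/C=C/c3ccc(O)cc3)cc(O)c2O1 | target

**Totals**
Total step count: 7. Longest linear sequence: 6 (steps 1, 2, 3, 4, 5, 7 from compound 1).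

**Steps most likely to fail and fallbacks**

Step 7 is the most exposed. The enynone can polymerise or be attacked at its enone, the vinylfuran can react as an extra-annular diene, and the hindered styrene or residual salts can stall the ruthenium catalyst. The fallback sets out from 10 and comes back at 20. It keeps the one-pot cycloaddition/metathesis but uses the small, more reactive dienophile but-3-yn-2-one, so the chalcone is built afterwards. The product is 1-[(2S)-5,8-dihydroxy-2-(4-hydroxy-4-methylpentyl)-2-methyl-2H-chromen-6-yl]ethan-1-one F4. Claisen–Schmidt condensation of F4 with 4-(oxan-2-yloxy)benzaldehyde (Ba(OH)2, MeOH, argon) gives (2E)-1-[(2S)-5,8-dihydroxy-2-(4-hydroxy-4-methylpentyl)-2-methyl-2H-chromen-6-yl]-3-[4-(oxan-2-yloxy)phenyl]prop-2-en-1-one F5. PPTS in ethanol then removes the acetal to give 20.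

Step 5 comes next. Palladium(0) can ionise the tertiary allylic vinylogous ester to a π-allyl complex, which would scramble or destroy the stereocentre. The fallback sets out from 8 and comes back at 10, and uses no palladium. Iodine–magnesium exchange (i-PrMgCl·LiCl, THF, −40 °C, one extra equivalent for the free OH) and addition to acetaldehyde give 4-{[(3S)-7-hydroxy-3,7-dimethyloct-1-en-3-yl]oxy}-3-(1-hydroxyethyl)furan-2(5H)-one F3. Selective mesylation of the secondary alcohol of F3 (MsCl, Et3N, 0 °C) and elimination with DBU give 10.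

Step 3 is the third risk. Wittig ring closure onto a hindered tertiary ester may be slow, the ylide can also engage the tertiary OH, and forcing temperatures invite a [3,3] shift of the tertiary allyl group. The fallback sets out from 1 and comes back at 7; it builds the butenolide around the ether oxygen. Base-catalysed oxa-Michael addition of 1 (NaH cat., THF, 0 °C) to methyl 4-[(tert-butyldimethylsilyl)oxy]but-2-ynoate gives methyl (2E)-4-[(tert-butyldimethylsilyl)oxy]-3-{[(3S)-3,7-dimethylocta-1,6-dien-3-yl]oxy}but-2-enoate F1. Bu4NF in THF frees the γ-hydroxyl of F1, which lactonises onto the cis ester to give 4-{[(3S)-3,7-dimethylocta-1,6-dien-3-yl]oxy}furan-2(5H)-one F2. Mukaiyama hydration of F2 under the conditions of step 2 gives 7.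

**Further compounds**
F1 | step 3 | methyl (2E)-4-[(tert-butyldimethylsilyl)oxy]-3-{[(3S)-3,7-dimethylocta-1,6-dien-3-yl]oxy}but-2-enoate | CC(C)=CCC[C@@](O/C(CO[Si](C)(C)C(C)(C)C)=C/C(=O)OC)(C)C=C
F2 | step 3 | 4-{[(3S)-3,7-dimethylocta-1,6-dien-3-yl]oxy}furan-2(5H)-one | CC(C)=CCC[C@@](OC1=CC(=O)OC1)(C)C=C
F3 | step 5 | 4-{[(3S)-7-hydroxy-3,7-dimethyloct-1-en-3-yl]oxy}-3-(1-hydroxyethyl)furan-2(5H)-one (carbinol epimers) | CC(C)(O)CCC[C@@](OC1=C(C(C)O)C(=O)OC1)(C)C=C
F4 | step 7 | 1-[(2S)-5,8-dihydroxy-2-(4-hydroxy-4-methylpentyl)-2-methyl-2H-chromen-6-yl]ethan-1-one | CC(C)(O)CCC[C@@]1(C)C=Cc2c(O)c(C(C)=O)cc(O)c2O1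
F5 | step 7 | (2E)-1-[(2S)-5,8-dihydroxy-2-(4-hydroxy-4-methylpentyl)-2-methyl-2H-chromen-6-yl]-3-[4-(oxan-2-yloxy)phenyl]prop-2-en-1-one (acetal epimers) | CC(C)(O)CCC[C@@]1(C)C=Cc2c(O)c(C(=O)/C=C/c3ccc(OC4CCCCO4)cc3)cc(O)c2O1
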